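Take a closed, stirred, isothermal vessel charged with G, D and a little J, and count the G that has reacted at a set time.

| setting | north-west | south | elm | birch | cedar |
|---|---|---|---|---|---|
| G | 16 mM | 16 mM | 16 mM | 16 mM | 16 mM |
| D | 2.7 equiv | 4.1 equiv | 2.00 equiv | 3.40 equiv | 2.60 equiv |
| J | 0.80 mM | 0.80 mM | 0.800 mM | 0.800 mM | 0.800 mM |
| remark | run made earlier | run made earlier |  |  |  |
| time |  |  | 2.0 h | 2.0 h | 2.0 h |

- north-west (time / min: G / %, E / %): 15.0: 70.4, 20.4; 30.0: 56.1, 31.8; 50.0: 42.2, 38.9; 60.0: 36.4, 40.4; 80.0: 30.3, 42.4; 90.0: 27.0, 43.5; 120: 20.0, 44.3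
- south (time / min: G / %, E / %): 15.0: 60.9, 30.5; 30.0: 41.7, 43.5; 50.0: 26.3, 49.5; 60.0: 21.9, 51.0; 80.0: 13.7, 50.2; 90.0: 10.8, 51.1; 120: 6.4, 50.6

(each reading ± 0.5 percentage points)

* part of the G that has reacted at the end, elm
* part of the G that has reacted at the end, birch
* part of the G that has reacted at the end, cedar
* what raising the equivalents of D from its lowest to its highest value here does to the part of the G that has reacted (changes below 5 percentage points count as none) (no change / it falls / it rises)

Build the flask one process at a time and test each version on the last readings of both runs, at 120 min. Let g be the share of G left, b the equivalents of D charged, a the D spent per G reacted, and W the exposure: rate constant times G charge times time. Both runs share the G charge and time of the new flasks, so they should share W.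

Start with the main step alone and [D] held at its charge, the pseudo-first-order picture: ln(1/g) = bW. North-west gives W = 0.596 and south 0.670, so the version fails.

Now let [D] fall as G reacts and integrate: ln[(b − a + ag)/(bg)] = (b − a)W. One D per G gives 0.740 and 0.803, still apart. Two D per G gives 1.02 and 1.02, a narrower gap. Keep a = 2 and the exposure of this time, W = 1.02.

Then the rest. E levels off near 44.3% in north-west and 50.6% in south while G keeps falling, so count G, not E. J is charged alike in both runs, so let W carry whatever it does.

Solved, g = (b − a)/(b·exp[(b − a)W] − a). Elm charges exactly the cost, so there g = 1/(1 + 2W). My reckoning gives 67.1% reacted in elm, 88.5% in birch and 78.5% in cedar: a rise of 21 percentage points.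

The forecast gives 66.5% for elm, 88.5% for birch and 78.4% for cedar, and says of the part reacted from the lowest D to the highest: it rises, in its words “Conversion therefore rises with D”.

The flask gives 68.1% in elm, 88.2% in birch and 78.8% in cedar; from the lowest D to the highest, it rises, by 20 points. Elm ends with 37.0% of its D free, a cost of 1.85 equivalents per G reacted, close to the two of the rule.

    G + D → Q + E (k = 0.490 M⁻¹ min⁻¹)
    D + Q ⇌ X, settled at all times (K = 33000 M⁻¹)
    E ⇌ L (K = 0.970, k = 0.0140 min⁻¹)
    G + J → Z (k = 14.0 M⁻¹ min⁻¹)

Use W again on elm at half the time: the exposure halves, so g = 49.6%, and elm holds 48.3% of its G at 1.00 h.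

Now cut elm's D to 0.500 equiv: W gives 20.7% reacted. The computed flask gives 24.8%, of which Z holds 5.00%.

The runs were computed with made-up constants.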